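The readings come from a simulation with made-up constants.

A small shortfall in the charge, 0.760 M of reagent against 0.80 M of substrate, gives me a clock for this flask.

all flasks: substrate 0.80 M

| flask | reagent | scavenger | remark | time |
|---|---|---|---|---|
| noon | 0.76 M | 1.3 M | run made earlier |  |
| autumn | 0.76 M | 1.4 M | run made earlier |  |
| west | 0.760 M | 1.20 M |  | 3.0 h |
| south | 0.760 M | 1.80 M |  | 3.0 h |

| run | time / h | substrate / % | target / % |
|---|---|---|---|
| noon | 0.250 | 74.2 | 8.0 |
| noon | 0.833 | 46.3 | 12.5 |
| noon | 1.33 | 35.9 | 13.9 |
| noon | 2.00 | 27.2 | 14.9 |
| noon | 3.00 | 20.7 | 16.1 |
| autumn | 0.250 | 74.1 | 7.8 |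
| autumn | 0.833 | 46.9 | 12.1 |
| autumn | 1.33 | 35.9 | 14.1 |
| autumn | 2.00 | 27.4 | 14.6 |
| autumn | 3.00 | 20.4 | 16.1 |

(standard deviation of a reading: 0.3 percentage points)



- part of the substrate that has reacted at the end, west
- part of the substrate that has reacted at the end, south
- what raising the concentration of scavenger from its lowest to its highest value here does to the part of the substrate that has reacted (changes below 5 percentage points count as none) (it falls / it rises / no change)

I write a for the fraction of its charge of substrate left and b for the same fraction of reagent, and I build the flask up one process at a time. First comes the main step, substrate with reagent, with the reagent held at its charge (the pseudo-first-order picture). The logarithm of a then falls on a straight line, and the first noon reading, 74.2% left at 0.250 h, carried on to 3.0 h gives 97.2% reacted, more than the 79.3% the noon run shows.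

Second, I let the reagent be spent one for one with the substrate, so a of 46.3% at 0.833 h in the noon run means b of 43.5%. For such a pair the common logarithm of a/b starts at zero and rises on a straight line in time, at a rate proportional to the excess of substrate over reagent in the charge. This noon reading puts it at 0.0274, which gives 0.0137 M⁻¹ min⁻¹: the log-gap clock, the rise of that logarithm per minute per unit of excess. Run on to 3.0 h, the clock gives a gap of 0.0985, so a/b is 1.25, and with b tied to a that means 79.4% reacted. The later readings took no part in this, so the 79.3% and 79.6% reacted in the noon and autumn runs are a real check.

Then the rest. The two runs, at 1.3 M and 1.4 M of scavenger, differ by 0.3 percentage points at 3.00 h against a scatter of 0.3 points, so I add no term for the scavenger and none for the target. My number stays 79.4% for west and for south, though 1.80 M lies beyond the runs.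

The forecast gives 79.4% for west, 79.6% for south and no change, “with no need for a scavenger term”.

West gives 79.2% and south 79.2%, so the trend is no change, with a change of 0.006 points.

    substrate + reagent → intermediate + released group (k = 0.0310 M⁻¹ min⁻¹)
    intermediate ⇌ target (K = 0.920, k = 0.260 min⁻¹)
    intermediate ⇌ isomer of the product (K = 2.60, k = 0.110 min⁻¹)
    reagent + released group ⇌ idle adduct, settled at all times (K = 1.90 M⁻¹)
    scavenger + released group → scavenged by-product (k = 5.10 M⁻¹ min⁻¹)
    released group → by-product carried off (k = 0.980 min⁻¹)

The clock of 0.0137 M⁻¹ min⁻¹ gave 79.4% on west, which stands at 79.2%. The neighbour of south charged with 1.4 M of substrate has a larger excess, 640 mM. In 3.0 h the clock then gives a gap of 1.58, so a/b is 37.7, which means 53.6% reacted and 1.23% of the reagent left. That flask gives 53.6% reacted, and the reagent, its limiting reagent, keeps 1.3% of its charge.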